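**Retrosynthetic overview**
1. The target is (13S)-15-acetoxylabd-7-en-17-oic acid. The carboxyl carbon (C8–C17) comes from Pd hydroxycarbonylation of the Δ7 enol triflate of a 17-nor-8-ketone.
2. The ketone comes from ozonolysis of the 8(17)-ene, made by dehydration of (13S)-labdane-8α,15-diol.
3. Key disconnection C11–C12: photo-electrochemical double decarboxylative coupling of ring-opened (+)-sclareolide (C1–C11) with ring-opened (R)-4-methyl-δ-valerolactone (C12–C16).
4. The lactone comes from (R)-citronellic acid by dealkenylative oxygenation (C5–C6 cut; C1 is later lost as CO2).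
5. Rings: no carbocycle is built. The trans-decalin (C5, C9, C10) is bought in sclareolide and C13 in citronellic acid; the only ring formed (δ-lactone 5) is transient.

Assumption: labdane numbering is used (C8 carries CO2H, C9 the side chain, C13 the side-chain methyl); (+)-sclareolide and (R)-(+)-citronellic acid are purchased.

**Step 1**
Reactants: 1 (R)-(+)-citronellic acid
Product: 5 (R)-4-methyltetrahydro-2H-pyran-2-one, via α-methoxy hydroperoxide 2 (not isolated), via TEMPO alkoxyamine acid 3 (not isolated), via hydroxy acid 4 (not isolated)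
Conditions: O3, MeOH, −78 °C; then FeSO4·7H2O (1.2 equiv), TEMPO (1.5 equiv), −78 °C → rt; then Zn, AcOH, 60 °C (one pot)
Reagents that add atoms: TEMPO, CC1(C)CCCC(C)(C)N1[O]
Why: Criegee ozonolysis in methanol releases acetone and leaves the C6 α-methoxy hydroperoxide, FeII reduction gives an alkoxy radical whose β-scission (methyl formate lost) leaves the primary C5 radical that TEMPO traps (dealkenylative oxygenation), and Zn/AcOH N–O cleavage is followed by spontaneous δ-lactonisation; the C3 stereocentre is never a radical or enolisable centre and stays (R).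

**Step 2**
Reactants: 6 (+)-sclareolide; 5 (R)-4-methyltetrahydro-2H-pyran-2-one (3 equiv)
Product: 9 (13S)-labdane-8α,15-diol, via potassium salt of ring-opened sclareolide 7 (not isolated), via potassium (3R)-5-hydroxy-3-methylpentanoate 8 (not isolated)
Conditions: KOH (1 equiv per lactone), MeOH–H2O, 60 °C, evaporate; then Fe(OTf)3/di(2-picolyl)amine (10 mol %), Ni(acac)2 (10 mol %), MeCN–H2O 9:1, 390 nm LEDs, graphite(+) at +0.7 V vs Ag/AgCl | Pt(−), undivided cell, 20 °C
Reagents that add atoms: none
Why: Proposed new method: a photo-electrochemical radical-sorting double decarboxylation in which both potassium carboxylates bind FeIII and lose CO2 after 390 nm LMCT homolysis, FeII is re-oxidised at the anode about 1.5 V below Kolbe potentials (so the hydroxyls, Ni(acac)2 and the product survive), the unhindered side-chain radical is held by Ni(acac)2 as an alkyl–NiIII species and the heavily β-branched C11 radical (too hindered to bind Ni or dimerise quickly) attacks that alkyl group by SH2 to forge C11–C12 while H2 forms at the cathode, with no stereocentre touched because C9 and C13 are only adjacent to the radical carbons; the closest known reaction types are mixed Kolbe electrolysis, FeIII-carboxylate LMCT photodecarboxylation and nickel-mediated SH2 radical-sorting alkyl–alkyl coupling.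

**Step 3**
Reactants: 9 (13S)-labdane-8α,15-diol
Product: 11 (13S)-labd-8(17)-en-15-yl acetate, via 8α-hydroxy 15-acetate 10 (not isolated)
Conditions: Ac2O (1.2 equiv), pyridine, DMAP (cat.), CH2Cl2, 0 °C → rt; then SOCl2 (3 equiv), −78 °C (one pot)
Reagents that add atoms: acetic anhydride, CC(=O)OC(C)=O
Why: The primary alcohol is acetylated selectively (the hindered tertiary 8α-OH is inert), then E2 dehydration of the chlorosulfite of the equatorial 8α-OH, which has no anti-periplanar ring hydrogen, eliminates towards the C17 methyl to give the exocyclic alkene; no stereocentre is affected.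

**Step 4**
Reactants: 11 (13S)-labd-8(17)-en-15-yl acetate
Product: 13 (13S)-8-oxo-17-norlabdan-15-yl acetate, via secondary ozonide 12 (not isolated)
Conditions: O3, CH2Cl2, −78 °C; then Me2S, −78 °C → rt
Reagents that add atoms: ozone, [O-][O+]=O
Why: Ozonolysis with reductive work-up excises C17 as formaldehyde; C9, now α to the ketone, keeps its equatorial β side chain, which is also the thermodynamically preferred epimer.

**Step 5**
Reactants: 13 (13S)-8-oxo-17-norlabdan-15-yl acetate
Product: 15 (13S)-8-(trifluoromethanesulfonyloxy)-17-norlabd-7-en-15-yl acetate, via potassium Δ7-enolate 14 (not isolated)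
Conditions: KHMDS (1.15 equiv), THF, −78 °C (ketone added to base); then PhNTf2 (1.3 equiv), −78 → 0 °C
Reagents that add atoms: N-phenyl-bis(trifluoromethanesulfonimide), FC(F)(F)S(=O)(=O)N(c1ccccc1)S(=O)(=O)C(F)(F)F
Why: Kinetic deprotonation takes the unhindered C7 methylene rather than the tertiary C9–H flanked by the quaternary C10 (and the ketone is far more acidic than the acetate), and O-triflation of the enolate fixes the Δ7 regiochemistry (kinetic enol triflate formation) without touching C9.

**Step 6**
Reactants: 15 (13S)-8-(trifluoromethanesulfonyloxy)-17-norlabd-7-en-15-yl acetate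
Product: 17 (13S)-15-acetoxylabd-7-en-17-oic acid (target), via potassium carboxylate 16 (not isolated)
Conditions: Pd(OAc)2 (5 mol %), dppf (10 mol %), CO (1 atm), KOAc (4 equiv), DMF–H2O 20:1, 60 °C; then 1 M HCl
Reagents that add atoms: carbon monoxide, [C-]#[O+]; water, O
Why: Pd-catalysed hydroxycarbonylation of the enol triflate (oxidative addition, CO insertion, hydrolysis of the acyl-Pd) forms the C8–C17 bond with the Δ7 position retained, and the neutral conditions leave the primary acetate intact.

**Compound list**
1 | (R)-(+)-citronellic acid, (3R)-3,7-dimethyloct-6-enoic acid | OC(=O)C[C@H](C)CCC=C(C)C | starting material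
2 | (3R)-6-hydroperoxy-6-methoxy-3-methylhexanoic acid (C6 epimers) | OC(=O)C[C@H](C)CCC(OC)OO | intermediate
3 | (3R)-3-methyl-5-[(2,2,6,6-tetramethylpiperidin-1-yl)oxy]pentanoic acid | OC(=O)C[C@H](C)CCON1C(C)(C)CCCC1(C)C | intermediate
4 | (3R)-5-hydroxy-3-methylpentanoic acid | OC(=O)C[C@H](C)CCO | intermediate
5 | (R)-4-methyltetrahydro-2H-pyran-2-one | O=C1C[C@H](C)CCO1 | intermediate
6 | (+)-sclareolide, (3aR,5aS,9aS,9bR)-3a,6,6,9a-tetramethyldecahydronaphtho[2,1-b]furan-2(1H)-one | C[C@]12CCCC([C@@H]1CC[C@@]3([C@@H]2CC(=O)O3)C)(C)C | starting material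
7 | potassium 8α-hydroxy-13,14,15,16-tetranorlabdan-12-oate (5α-H, 9α-H, 10β-Me, 8β-Me) | [K+].[O-]C(=O)C[C@H]1[C@](C)(O)CC[C@H]2C(C)(C)CCC[C@]12C | intermediate
8 | potassium (3R)-5-hydroxy-3-methylpentanoate | [K+].[O-]C(=O)C[C@H](C)CCO | intermediate
9 | (13S)-labdane-8α,15-diol (5α-H, 9α-H, 10β-Me, 8β-Me) | OCC[C@@H](C)CC[C@H]1[C@](C)(O)CC[C@H]2C(C)(C)CCC[C@]12C | intermediate
10 | (13S)-8α-hydroxylabdan-15-yl acetate | CC(=O)OCC[C@@H](C)CC[C@H]1[C@](C)(O)CC[C@H]2C(C)(C)CCC[C@]12C | intermediate
11 | (13S)-labd-8(17)-en-15-yl acetate | CC(=O)OCC[C@@H](C)CC[C@H]1C(=C)CC[C@H]2C(C)(C)CCC[C@]12C | intermediate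
12 | secondary ozonide of 11 (spiro-1,2,4-trioxolane at C8, C8 configuration undefined) | CC(=O)OCC[C@@H](C)CC[C@H]1C3(OCOO3)CC[C@H]2C(C)(C)CCC[C@]12C | intermediate
13 | (13S)-8-oxo-17-norlabdan-15-yl acetate (9α-H, side chain β-equatorial) | CC(=O)OCC[C@@H](C)CC[C@H]1C(=O)CC[C@H]2C(C)(C)CCC[C@]12C | intermediate
14 | potassium Δ7-enolate of 13 | CC(=O)OCC[C@@H](C)CC[C@H]1C([O-])=CC[C@H]2C(C)(C)CCC[C@]12C.[K+] | intermediate
15 | (13S)-8-(trifluoromethanesulfonyloxy)-17-norlabd-7-en-15-yl acetate | CC(=O)OCC[C@@H](C)CC[C@H]1C(OS(=O)(=O)C(F)(F)F)=CC[C@H]2C(C)(C)CCC[C@]12C | intermediate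
16 | potassium (13S)-15-acetoxylabd-7-en-17-oate | CC(=O)OCC[C@@H](C)CC[C@H]1C(C(=O)[O-])=CC[C@H]2C(C)(C)CCC[C@]12C.[K+] | intermediate
17 | (13S)-15-acetoxylabd-7-en-17-oic acid (5α-H, 9α-H, 10β-Me) | CC(=O)OCC[C@@H](C)CC[C@H]1C(C(=O)O)=CC[C@H]2C(C)(C)CCC[C@]12C | target

**Step count**
Total: 6 steps (three are one-pot, multi-stage operations). Longest linear sequence: 6 steps (1 → 17); sclareolide 6 enters at step 2.

**Steps most likely to fail**

Step 2 (the proposed new coupling). Risks are cross-selectivity between two primary radicals, competing LMCT at the free hydroxyls and iron hydrolysis in the bicarbonate medium. The fallback uses known chemistry and changes the principle from catalytic radical sorting in solution to statistical coupling at an electrode. It sets out from 5 and 6, which are saponified to the same salts 7 and 8. Classical mixed Kolbe electrolysis follows (smooth Pt anode, MeOH–H2O, high current density, fivefold excess of 8), and 9 is separated from the two symmetric dimers. It comes back to the route at 9 and makes no new compound (F0).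

Step 1. The Criegee cleavage of the trisubstituted alkene may partly place the carbonyl oxide on the acetone fragment, and the three-stage one-pot sequence may not telescope cleanly. The fallback sets out from 1. Ozonolysis with Me2S work-up, which is indifferent to the direction of Criegee cleavage, gives (3R)-3-methyl-6-oxohexanoic acid F1. TMSCl/Et3N in DMF gives trimethylsilyl (3R)-3-methyl-6-(trimethylsilyloxy)hex-5-enoate F2. A second ozonolysis with NaBH4 work-up cuts C5=C6 and reduces to hydroxy acid 4, which lactonises on acidification. The fallback comes back to the route at 5.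

Step 5. Risks are incomplete or non-regioselective enolisation of the hindered ketone and base damage to the acetate. The fallback sets out from 13. Condensation with 2,4,6-triisopropylbenzenesulfonyl hydrazide gives the trisylhydrazone F3. Excess n-BuLi (THF/TMEDA, −78 → 0 °C; the acetate is consumed) triggers the Shapiro fragmentation to the C8 vinyllithium 15-alkoxide F4. CO2 quench and acidification give (13S)-15-hydroxylabd-7-en-17-oic acid F5. Ac2O/pyridine with aqueous bicarbonate work-up re-installs the acetate. The fallback comes back to the route at 17.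

**Further compounds**
F1 | step 1 | (3R)-3-methyl-6-oxohexanoic acid | OC(=O)C[C@H](C)CCC=O
F2 | step 1 | trimethylsilyl (3R)-3-methyl-6-(trimethylsilyloxy)hex-5-enoate | C[Si](C)(C)OC(=O)C[C@H](C)CC=CO[Si](C)(C)C
F0 | step 2 | none | none
F3 | step 5 | 2,4,6-triisopropylbenzenesulfonylhydrazone of 13 | CC(=O)OCC[C@@H](C)CC[C@H]1C(=NNS(=O)(=O)c3c(C(C)C)cc(C(C)C)cc3C(C)C)CC[C@H]2C(C)(C)CCC[C@]12C
F4 | step 5 | (13S)-8-lithio-17-norlabd-7-en-15-olate, lithium salt | [Li+].[O-]CC[C@@H](C)CC[C@H]1C([Li])=CC[C@H]2C(C)(C)CCC[C@]12C
F5 | step 5 | (13S)-15-hydroxylabd-7-en-17-oic acid | OCC[C@@H](C)CC[C@H]1C(C(=O)O)=CC[C@H]2C(C)(C)CCC[C@]12C
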